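The benzo ring of the N–H indole is built last. That ring (C3a, C4, C5, C6, C7, C7a) carries only the C6 prenyl group. So C7a–C7–C6–C5 can come from C3–C6 of a 5-prenylpyridazine, and C3a–C4 from a terminal alkyne. One thermal alkyne–pyridazine [4+2] cycloaddition followed by N2 extrusion forms C3a–C7a and C4–C5. It closes the benzene and pyrroline rings at once, with the N1′–C3 bond to the second indole already in place. The precursor is a methyl N-(5-prenylpyridazin-3-yl)carbamate whose nitrogen bears a CH2–CH(6-prenylindol-1-yl)–C≡CH chain. Hydrolysis and dehydrogenation then give the target.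

Key step: step 10

Assumption: prenyl means 3-methylbut-2-en-1-yl. The target is achiral, so the single sp3 stereocentre carried through the middle of the route is left racemic and disappears in the last step.

Step 1
Reactants: 1 6-bromoindole; 2 prenylboronic acid pinacol ester [4,4,5,5-tetramethyl-2-(3-methylbut-2-enyl)-1,3,2-dioxaborolane]
Product: 3 6-prenylindole [6-(3-methylbut-2-enyl)-1H-indole]
Conditions: Pd(OAc)2 (cat.), QPhos (C5Ph5)Fe(C5H4P(t-Bu)2) (cat.), KF, toluene/H2O, 70 °C
Reagents that add atoms: none
Why: Suzuki–Miyaura coupling of an aryl bromide with an allylic boronate: the aryl(η3-prenyl)palladium species, held by a bulky electron-rich di-tert-butylphosphine, equilibrates before reductive elimination and couples at its unhindered CH2 terminus, so the linear prenyl arene should result, and the mild fluoride base tolerates the free N–H.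

Step 2
Reactants: 3 6-prenylindole; 4 methyl bromoacetate
Product: 5 methyl 2-(6-prenylindol-1-yl)acetate
Conditions: NaH, DMF, 0 °C to rt
Reagents that add atoms: none
Why: SN2 N-alkylation of the sodium indolide, which in a dipolar aprotic solvent reacts at nitrogen with a reactive α-bromo ester while the prenyl group stays inert.

Step 3
Reactants: 6 tert-butyl carbamate; 7 formaldehyde (37% aqueous); 8 sodium 4-methylbenzenesulfinate
Product: 9 tert-butyl N-[(4-methylphenyl)sulfonylmethyl]carbamate
Conditions: HCO2H, MeOH/H2O, rt
Reagents that add atoms: none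
Why: Three-component Mannich-type condensation to an α-amido sulfone: carbamate and formaldehyde give the N-hydroxymethyl adduct, formic acid ionises it, the sulfinate captures the N-acyliminium ion through sulfur, and this weak acid at room temperature leaves the Boc group intact.

Step 4
Reactants: 5 methyl 2-(6-prenylindol-1-yl)acetate; 9 tert-butyl N-[(4-methylphenyl)sulfonylmethyl]carbamate
Product: 11 methyl 3-(tert-butoxycarbonylamino)-2-(6-prenylindol-1-yl)propanoate (racemic), via N-Boc-methanimine 10 (not isolated)
Conditions: LiN(SiMe3)2 (2.1 equiv), THF, −78 °C; then 9, −78 to −40 °C; aq NH4Cl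
Reagents that add atoms: none
Why: Mannich addition of a lithium ester enolate to an N-Boc imine released in situ from an α-amido sulfone: one equivalent of base enolises 5, the other eliminates sulfinate from 9, and 10 is trapped cold before it can oligomerise; the new stereocentre forms as a racemate, which is acceptable because step 12 erases it, and a carbamate rather than an imide is placed on nitrogen because it withstands the hydride and carbonate of step 5 and is a poor leaving group for β-elimination.

Step 5
Reactants: 11 methyl 3-(tert-butoxycarbonylamino)-2-(6-prenylindol-1-yl)propanoate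
Product: 13 tert-butyl N-[2-(6-prenylindol-1-yl)but-3-ynyl]carbamate (racemic), via Boc-amino aldehyde 12 (not isolated)
Conditions: i-Bu2AlH (2.2 equiv), CH2Cl2, −78 °C; MeOH; then K2CO3, dimethyl (1-diazo-2-oxopropyl)phosphonate, −78 °C to rt; aq potassium sodium tartrate
Reagents that add atoms: dimethyl (1-diazo-2-oxopropyl)phosphonate, CC(=O)C(=[N+]=[N-])P(=O)(OC)OC (supplies the terminal alkyne carbon)
Why: Partial ester reduction telescoped with the Ohira–Bestmann (Seyferth–Gilbert type) homologation, a known one-flask ester-to-alkyne conversion for N-Boc amino esters: the first hydride only removes the N–H proton, the second stops at the aluminium hemiacetal at −78 °C, methanol frees aldehyde 12, and the diazophosphonate anion converts it to the alkyne faster than the poor carbamate leaving group can be lost, while enolisation is harmless at a racemic centre.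

Step 6
Reactants: 13 tert-butyl N-[2-(6-prenylindol-1-yl)but-3-ynyl]carbamate
Product: 15 2-(6-prenylindol-1-yl)but-3-yn-1-amine (racemic), via trimethylsilyl carbamate 14 (not isolated)
Conditions: Me3SiOTf, 2,6-lutidine, CH2Cl2, 0 °C; then MeOH, rt
Reagents that add atoms: trimethylsilyl trifluoromethanesulfonate, C[Si](C)(C)OS(=O)(=O)C(F)(F)F (its Me3Si group is held only in 14 and is lost again before 15)
Why: Boc cleavage through a silyl carbamate: silylation of the carbonyl oxygen releases the tert-butyl group as isobutene to the hindered pyridine base, and methanol then desilylates and decarboxylates 14, so no free Brønsted acid meets the trisubstituted alkene or the indole.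

Step 7
Reactants: 16 3,5-dichloropyridazine; 2 prenylboronic acid pinacol ester
Product: 17 3-chloro-5-prenylpyridazine
Conditions: Pd(OAc)2 (cat.), QPhos (C5Ph5)Fe(C5H4P(t-Bu)2) (cat.), KF, toluene/H2O, 70 °C
Reagents that add atoms: none
Why: Ligand-controlled site-selective Suzuki–Miyaura coupling: chelating phosphines send zerovalent palladium into the C3–Cl bond next to nitrogen, whereas this bulky monodentate phosphine is known to switch oxidative addition of 3,5-dichloropyridazine to C5–Cl, the prenyl group is delivered through its CH2 terminus as in step 1, and the C3–Cl bond needed in step 8 is kept.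

Step 8
Reactants: 15 2-(6-prenylindol-1-yl)but-3-yn-1-amine; 17 3-chloro-5-prenylpyridazine
Product: 18 N-[2-(6-prenylindol-1-yl)but-3-ynyl]-5-prenylpyridazin-3-amine (racemic)
Conditions: i-Pr2NEt, NMP, 130 °C, sealed tube, Ar
Reagents that add atoms: none
Why: Nucleophilic aromatic substitution (addition–elimination): C3 lies α to a ring nitrogen, so the primary amine adds to give a nitrogen-stabilised anionic σ-adduct and chloride leaves, and a hindered tertiary amine as the only base is too weak to shift the propargylic hydrogen or the doubly activated CH2 of the pyridazinyl prenyl group.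

Step 9
Reactants: 18 N-[2-(6-prenylindol-1-yl)but-3-ynyl]-5-prenylpyridazin-3-amine
Product: 19 methyl N-[2-(6-prenylindol-1-yl)but-3-ynyl]-N-(5-prenylpyridazin-3-yl)carbamate (racemic)
Conditions: ClCO2Me, i-Pr2NEt, DMAP (cat.), CH2Cl2, 0 °C to rt
Reagents that add atoms: methyl chloroformate, COC(=O)Cl
Why: N-acylation of a secondary heteroarylamine with a chloroformate under DMAP catalysis: any acylation at ring nitrogen is reversible and drains to the exocyclic carbamate, and no strong base is present that could metalate the alkyne.

Step 10
Reactants: 19 methyl N-[2-(6-prenylindol-1-yl)but-3-ynyl]-N-(5-prenylpyridazin-3-yl)carbamate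
Product: 21 methyl 6-prenyl-3-(6-prenylindol-1-yl)indoline-1-carboxylate (racemic), via diazabicyclooctatriene cycloadduct 20 (not isolated)
Conditions: 1,3,5-triisopropylbenzene (0.01 M, degassed), BHT (cat.), silanised glass, Ar, 230 °C
Reagents that add atoms: none
Why: The carbamoylated pyridazine serves as the LUMO-controlled diene and the pendant C≡C–H as the dienophile in an intramolecular inverse-electron-demand [4+2] cycloaddition across C3 and C6, giving the 2,3-diazabicyclo[2.2.2]octatriene 20, which expels N2 by retro-[4+2] and aromatises irreversibly. The closest known reaction is the thermal alkyne–1,2-diazine Diels–Alder conversion of N-acyl 3-(but-3-ynylamino)pyridazines into N-acylindolines, of which this is a direct application. The pyrroline ring closes through the three-atom N–CH2–CH tether when the internal alkyne carbon bonds to pyridazine C3 (5-exo-dig in sense, bond C3a–C7a), and the six-membered carbocycle closes in the same concerted event when the terminal alkyne carbon bonds to C6 (bond C4–C5), becoming the benzene ring once N2 has left. No stereocentre is created, since the bridgeheads of 20 vanish on aromatisation and the existing centre (indoline C3) is a racemic spectator. The tether fixes the regiochemistry, so pyridazine C5 can only become indoline C6; the alkyne is favoured over the indole C2=C3 bond and the prenyl alkenes because the indole would need a longer, six-ring-forming tether and loss of aromaticity, and the prenyl alkenes a bimolecular encounter that high dilution suppresses. The methoxycarbonyl group withdraws the amino lone pair from the diene and favours the rotamer that holds the chain over the ring, the branch at the propargylic carbon favours the folded conformer, and acid-free glass, degassing and a radical inhibitor protect the prenyl groups and the propargylic C–N bond.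

Step 11
Reactants: 21 methyl 6-prenyl-3-(6-prenylindol-1-yl)indoline-1-carboxylate
Product: 22 6-prenyl-3-(6-prenylindol-1-yl)indoline (racemic)
Conditions: KOH (excess), EtOH/H2O, 85 °C, Ar
Reagents that add atoms: none
Why: Base-mediated carbamate hydrolysis (BAc2) followed by spontaneous decarboxylation: the anilide-type nitrogen is a comparatively good leaving group, and the isolated trisubstituted alkenes, the N-alkylindole and the C3–N bond have no pathway under aqueous hydroxide at this temperature.

Step 12
Reactants: 22 6-prenyl-3-(6-prenylindol-1-yl)indoline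
Product: 23 6-prenyl-3-(6-prenylindol-1-yl)-1H-indole (target)
Conditions: MnO2 (activated, excess), CH2Cl2, rt
Reagents that add atoms: none
Why: MnO2 dehydrogenation of an N–H indoline to the indole, driven by aromatisation: it removes the C2 and C3 hydrogens and so erases the only stereocentre, and at room temperature it does not attack the allylic or benzylic C–H bonds of the prenyl groups.

Compound list
1 | 6-bromoindole | Brc1ccc2cc[nH]c2c1 | starting material
2 | prenylboronic acid pinacol ester | CC(C)=CCB1OC(C)(C)C(C)(C)O1 | starting material
3 | 6-prenylindole | CC(C)=CCc1ccc2cc[nH]c2c1 | intermediate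
4 | methyl bromoacetate | COC(=O)CBr | starting material
5 | methyl 2-(6-prenylindol-1-yl)acetate | COC(=O)Cn1ccc2ccc(CC=C(C)C)cc21 | intermediate
6 | tert-butyl carbamate | CC(C)(C)OC(N)=O | starting material
7 | formaldehyde | C=O | starting material
8 | sodium 4-methylbenzenesulfinate | Cc1ccc(cc1)S(=O)[O-].[Na+] | starting material
9 | tert-butyl N-[(4-methylphenyl)sulfonylmethyl]carbamate | CC(C)(C)OC(=O)NCS(=O)(=O)c1ccc(C)cc1 | intermediate
10 | tert-butyl N-methylidenecarbamate (N-Boc-methanimine, not isolated) | CC(C)(C)OC(=O)N=C | intermediate
11 | methyl 3-(tert-butoxycarbonylamino)-2-(6-prenylindol-1-yl)propanoate (racemic) | COC(=O)C(CNC(=O)OC(C)(C)C)n1ccc2ccc(CC=C(C)C)cc21 | intermediate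
12 | tert-butyl N-[3-oxo-2-(6-prenylindol-1-yl)propyl]carbamate (racemic, not isolated) | O=CC(CNC(=O)OC(C)(C)C)n1ccc2ccc(CC=C(C)C)cc21 | intermediate
13 | tert-butyl N-[2-(6-prenylindol-1-yl)but-3-ynyl]carbamate (racemic) | C#CC(CNC(=O)OC(C)(C)C)n1ccc2ccc(CC=C(C)C)cc21 | intermediate
14 | trimethylsilyl N-[2-(6-prenylindol-1-yl)but-3-ynyl]carbamate (racemic, not isolated) | C#CC(CNC(=O)O[Si](C)(C)C)n1ccc2ccc(CC=C(C)C)cc21 | intermediate
15 | 2-(6-prenylindol-1-yl)but-3-yn-1-amine (racemic) | C#CC(CN)n1ccc2ccc(CC=C(C)C)cc21 | intermediate
16 | 3,5-dichloropyridazine | Clc1cnnc(Cl)c1 | starting material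
17 | 3-chloro-5-prenylpyridazine | Clc1cc(CC=C(C)C)cnn1 | intermediate
18 | N-[2-(6-prenylindol-1-yl)but-3-ynyl]-5-prenylpyridazin-3-amine (racemic) | C#CC(CNc1cc(CC=C(C)C)cnn1)n1ccc2ccc(CC=C(C)C)cc21 | intermediate
19 | methyl N-[2-(6-prenylindol-1-yl)but-3-ynyl]-N-(5-prenylpyridazin-3-yl)carbamate (racemic) | C#CC(CN(C(=O)OC)c1cc(CC=C(C)C)cnn1)n1ccc2ccc(CC=C(C)C)cc21 | intermediate
20 | pyrrolidine-fused 2,3-diazabicyclo[2.2.2]octa-2,5,7-triene cycloadduct of 19 (racemic diastereomer mixture, not isolated) | COC(=O)N1CC(n2ccc3ccc(CC=C(C)C)cc32)C4=CC5N=NC14C=C5CC=C(C)C | intermediate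
21 | methyl 6-prenyl-3-(6-prenylindol-1-yl)indoline-1-carboxylate (racemic) | COC(=O)N1CC(n2ccc3ccc(CC=C(C)C)cc32)c2ccc(CC=C(C)C)cc21 | intermediate
22 | 6-prenyl-3-(6-prenylindol-1-yl)indoline (racemic) | C1Nc2cc(CC=C(C)C)ccc2C1n1ccc2ccc(CC=C(C)C)cc21 | intermediate
23 | 6-prenyl-3-(6-prenylindol-1-yl)-1H-indole | CC(C)=CCc1ccc2c(-n3ccc4ccc(CC=C(C)C)cc43)c[nH]c2c1 | target

Total step count: 12.
Longest linear sequence: 10 (steps 1, 2, 4, 5, 6, 8, 9, 10, 11, 12). Steps 3 and 7 are side branches.

Steps most likely to fail

1. Step 10.
- **Risk:** The diazine carries no activating group beyond the carbamate, so cycloaddition may be slow. At 230 °C several processes could then compete: cleavage or sigmatropic migration of the propargylic C–N bond, cycloaddition of the indole C2=C3 bond onto the diazine, or thermal expulsion of the indolyl group from C3 of the freshly formed indoline.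
- **Fallback:** This gives up ring construction and makes the N1′–C3 bond directly by a copper-catalysed Ullmann–Goldberg N-arylation. It sets out from 3 and comes back to the route at 23. Compound 3 is iodinated at C3 (I2, KOH, DMF, rt) to 3-iodo-6-prenyl-1H-indole F1. This is N-sulfonylated (TsCl, NaH, THF, 0 °C) to 3-iodo-6-prenyl-1-tosylindole F2. F2 is coupled with a second portion of 3 (CuI, trans-N,N′-dimethylcyclohexane-1,2-diamine, K3PO4, toluene, 110 °C) to 6-prenyl-3-(6-prenylindol-1-yl)-1-tosylindole F3. Detosylation (KOH, MeOH/THF, 60 °C) gives 23.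

2. Step 8.
- **Risk:** Displacement at the only moderately activated C3–Cl bond by a β-branched amine may be sluggish. Long heating could then allow propargyl-to-allene isomerisation, or migration of the pyridazinyl prenyl double bond into conjugation.
- **Fallback:** The thermal substitution is replaced by a Buchwald–Hartwig amination at lower temperature, with the alkyne masked so that it cannot enter palladium-mediated alkynylation or hydroamination. It sets out from 13 (with 17) and comes back at 19.
  - Compound 13 is doubly lithiated and C-silylated (n-BuLi, 2.1 equiv, THF, −78 °C; i-Pr3SiOTf, 1.05 equiv) to tert-butyl N-[2-(6-prenylindol-1-yl)-4-(triisopropylsilyl)but-3-ynyl]carbamate F4.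
  - Me3SiOTf/2,6-lutidine converts it to trimethylsilyl N-[2-(6-prenylindol-1-yl)-4-(triisopropylsilyl)but-3-ynyl]carbamate F5, and methanol then releases 2-(6-prenylindol-1-yl)-4-(triisopropylsilyl)but-3-yn-1-amine F6.
  - Coupling with 17 (Pd(OAc)2, rac-BINAP, Cs2CO3, toluene, 90 °C) gives N-[2-(6-prenylindol-1-yl)-4-(triisopropylsilyl)but-3-ynyl]-5-prenylpyridazin-3-amine F7.
  - Acylation as in step 9 gives methyl N-[2-(6-prenylindol-1-yl)-4-(triisopropylsilyl)but-3-ynyl]-N-(5-prenylpyridazin-3-yl)carbamate F8.
  - Bu4NF buffered with AcOH (THF, 0 °C) unmasks 19.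

3. Step 7.
- **Risk:** The allylic unit may be transferred through its tertiary terminus, the allylic boronate may protodeboronate before transmetalation, or oxidative addition at C3–Cl may compete.
- **Fallback:** The prenyl group is assembled in two stages so that no linear/branched choice arises. It sets out from 16 and comes back at 17. Compound 16 is coupled under the same C5-directing catalyst with the symmetrical allyl donor allylboronic acid pinacol ester to give 5-allyl-3-chloropyridazine F9. Olefin cross-metathesis with 2-methylbut-2-ene as solvent (second-generation Grubbs catalyst RuCl2(=CHPh)(PCy3)(H2IMes), 40 °C) then converts F9 to 17. Any C3-coupled isomer is removed by chromatography at the stage of F9.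

Further compounds
F1 | step 10 | 3-iodo-6-prenyl-1H-indole | CC(C)=CCc1ccc2c(I)c[nH]c2c1
F2 | step 10 | 3-iodo-6-prenyl-1-tosylindole | CC(C)=CCc1ccc2c(I)cn(S(=O)(=O)c3ccc(C)cc3)c2c1
F3 | step 10 | 6-prenyl-3-(6-prenylindol-1-yl)-1-tosylindole | CC(C)=CCc1ccc2c(-n3ccc4ccc(CC=C(C)C)cc43)cn(S(=O)(=O)c3ccc(C)cc3)c2c1
F4 | step 8 | tert-butyl N-[2-(6-prenylindol-1-yl)-4-(triisopropylsilyl)but-3-ynyl]carbamate (racemic) | CC(C)[Si](C#CC(CNC(=O)OC(C)(C)C)n1ccc2ccc(CC=C(C)C)cc21)(C(C)C)C(C)C
F5 | step 8 | trimethylsilyl N-[2-(6-prenylindol-1-yl)-4-(triisopropylsilyl)but-3-ynyl]carbamate (racemic) | CC(C)[Si](C#CC(CNC(=O)O[Si](C)(C)C)n1ccc2ccc(CC=C(C)C)cc21)(C(C)C)C(C)C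
F6 | step 8 | 2-(6-prenylindol-1-yl)-4-(triisopropylsilyl)but-3-yn-1-amine (racemic) | CC(C)[Si](C#CC(CN)n1ccc2ccc(CC=C(C)C)cc21)(C(C)C)C(C)C
F7 | step 8 | N-[2-(6-prenylindol-1-yl)-4-(triisopropylsilyl)but-3-ynyl]-5-prenylpyridazin-3-amine (racemic) | CC(C)[Si](C#CC(CNc1cc(CC=C(C)C)cnn1)n1ccc2ccc(CC=C(C)C)cc21)(C(C)C)C(C)C
F8 | step 8 | methyl N-[2-(6-prenylindol-1-yl)-4-(triisopropylsilyl)but-3-ynyl]-N-(5-prenylpyridazin-3-yl)carbamate (racemic) | CC(C)[Si](C#CC(CN(C(=O)OC)c1cc(CC=C(C)C)cnn1)n1ccc2ccc(CC=C(C)C)cc21)(C(C)C)C(C)C
F9 | step 7 | 5-allyl-3-chloropyridazine | C=CCc1cnnc(Cl)c1
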